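**Plan**
- Retrosynthesis: the acrylic acid side chain is cut at its C=C bond (Wittig, from a C4 aldehyde); C2 is taken back to a carbonyl and the hydrogens at C1 and C7a to a C1=C7a alkene. The 2-methylcyclopentenone thus revealed is cut at C3a–C7a, C1–C2 and C2–C3 (alkyne + alkene + CO), which opens both rings to an acyclic dienyne.
- Enabling feature: in the cyclopentane ring C1–C2–C3–C3a–C7a the only methylene, C2, lies between the two CH(CH3) carbons C1 and C3, and the ring shares the C3a–C7a bond with the cyclohexene ring. With C2 as C=O and C1=C7a, this is the product pattern of an intramolecular Pauson–Khand reaction of a 1,7-enyne.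
- Forward: the chain is built on a butyrolactone (phenyl addition, two alkylations), opened by a lactol Wittig reaction and extended by iodo-olefination and Sonogashira coupling. Both carbocycles then form in one step, followed by redox adjustment and attachment of the side chain.
- Stereochemistry: C5 from the Rh/(R)-BINAP phenyl addition; C4 from enolate alkylation anti to phenyl; C3 and C3a in the key step (Z-alkene geometry, face-selective insertion); C7a and C1 from hydroxyl-directed hydrogenation; the E-alkene from a stabilised ylide.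

Key step: step 11

Convention and assumption: ring atoms carry the hexahydro-1H-indene numbers of the target (C4 quaternary, C5 benzylic, C3a/C7a fusion), β is the face bearing 4-ethyl and 5-phenyl, TBS is tert-butyldimethylsilyl; the sense of induction in step 1 is assumed to follow that known for cyclic enones, so that (R)-BINAP gives the (R) lactone.

**Step 1**
Reactants: 1 furan-2(5H)-one; 2 phenylboronic acid
Product: 3 (R)-4-phenyldihydrofuran-2(3H)-one
Conditions: Rh(acac)(C2H4)2 (3 mol%), (R)-BINAP (3.3 mol%), dioxane/H2O 10:1, 100 °C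
Reagents that add atoms: none
Why: Hayashi–Miyaura rhodium-catalysed asymmetric conjugate addition of an arylboronic acid to an unsaturated lactone, in which the (R)-BINAP–rhodium–phenyl species adds to one enantioface of the butenolide and so sets the benzylic centre that becomes C5.

**Step 2**
Reactants: 3 (R)-4-phenyldihydrofuran-2(3H)-one; 4 iodoethane
Product: 6 (3S,4R)-3-ethyl-4-phenyldihydrofuran-2(3H)-one, via lithium enolate 5 (not isolated)
Conditions: LiN(i-Pr)2, THF, −78 °C; then EtI, DMPU, −78 → −30 °C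
Reagents that add atoms: none
Why: Lactone enolate alkylation, with iodoethane entering anti to the neighbouring phenyl group; the C3 configuration is of no consequence because this centre is enolised again in step 3.

**Step 3**
Reactants: 6 (3S,4R)-3-ethyl-4-phenyldihydrofuran-2(3H)-one; 7 benzyl chloromethyl ether
Product: 9 (3R,4S)-3-[(benzyloxy)methyl]-3-ethyl-4-phenyldihydrofuran-2(3H)-one, via lithium enolate 8 (not isolated)
Conditions: LiN(i-Pr)2, THF, −78 °C; then BnOCH2Cl, −78 → −20 °C
Reagents that add atoms: none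
Why: Second lactone enolate alkylation, in which the planar enolate is attacked by the reactive chloromethyl ether on the face opposite the C4 phenyl group, so that the quaternary centre (C4 of the target) forms with CH2OBn trans and ethyl cis to phenyl.

**Step 4**
Reactants: 9 (3R,4S)-3-[(benzyloxy)methyl]-3-ethyl-4-phenyldihydrofuran-2(3H)-one
Product: 10 (3R,4S)-3-ethyl-3-(hydroxymethyl)-4-phenyldihydrofuran-2(3H)-one
Conditions: H2 (1 atm), 10% Pd/C, EtOAc, rt
Reagents that add atoms: none
Why: Hydrogenolysis of a benzyl ether over palladium on carbon, done here while the molecule still has no alkene, leaves the lactone and the C-phenyl group untouched.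

**Step 5**
Reactants: 10 (3R,4S)-3-ethyl-3-(hydroxymethyl)-4-phenyldihydrofuran-2(3H)-one
Product: 11 (3R,4S)-3-[(TBS-oxy)methyl]-3-ethyl-4-phenyldihydrofuran-2(3H)-one
Conditions: TBSCl, imidazole, DMF, rt
Reagents that add atoms: tert-butyldimethylsilyl chloride, CC(C)(C)[Si](C)(C)Cl
Why: Imidazole-promoted silylation of a primary alcohol gives a silyl ether that should withstand the hydride, ylide, cobalt, iridium and radical steps ahead and is removed by fluoride in step 16.

**Step 6**
Reactants: 11 (3R,4S)-3-[(TBS-oxy)methyl]-3-ethyl-4-phenyldihydrofuran-2(3H)-one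
Product: 12 (3R,4S)-3-[(TBS-oxy)methyl]-3-ethyl-4-phenyltetrahydrofuran-2-ol (lactol; anomer mixture)
Conditions: i-Bu2AlH (1.1 equiv), CH2Cl2, −78 °C; aq potassium sodium tartrate
Reagents that add atoms: none
Why: Partial reduction of a lactone with i-Bu2AlH at low temperature stops at the aluminium hemiacetal, which the adjacent quaternary carbon further shields from over-reduction.

**Step 7**
Reactants: 12 lactol
Product: 14 (2S,3R,4Z)-3-[(TBS-oxy)methyl]-3-ethyl-2-phenylhex-4-en-1-ol, via hydroxy aldehyde 13 (not isolated)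
Conditions: [Ph3PEt]Br, KN(SiMe3)2, THF, 0 °C; then 12, 0 → 50 °C
Reagents that add atoms: ethyltriphenylphosphonium bromide, CC[P+](c1ccccc1)(c1ccccc1)c1ccccc1.[Br-]
Why: Wittig olefination of a lactol through its open hydroxy aldehyde form, in which the salt-free non-stabilised ethylidene ylide and the α-quaternary aldehyde should give the Z-propenyl group under kinetic control and release the primary alcohol needed next.

**Step 8**
Reactants: 14 (2S,3R,4Z)-3-[(TBS-oxy)methyl]-3-ethyl-2-phenylhex-4-en-1-ol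
Product: 15 (2S,3R,4Z)-3-[(TBS-oxy)methyl]-3-ethyl-2-phenylhex-4-enal
Conditions: Dess–Martin periodinane, NaHCO3, CH2Cl2, 0 °C → rt
Reagents that add atoms: none
Why: Dess–Martin oxidation of a primary alcohol under buffered, non-basic conditions should give the α-phenyl aldehyde without epimerising its α-centre, which the adjacent quaternary carbon also shields.

**Step 9**
Reactants: 15 (2S,3R,4Z)-3-[(TBS-oxy)methyl]-3-ethyl-2-phenylhex-4-enal
Product: 16 (2Z,4S,5R,6Z)-5-[(TBS-oxy)methyl]-5-ethyl-2-iodo-4-phenylocta-2,6-diene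
Conditions: [Ph3PEt]I, n-BuLi, THF, rt; I2, −78 °C; NaN(SiMe3)2, −20 °C; then 15, −78 → −20 °C
Reagents that add atoms: ethyltriphenylphosphonium iodide, CC[P+](c1ccccc1)(c1ccccc1)c1ccccc1.[I-]; iodine, II
Why: Stork–Zhao-type iodo-olefination with (1-iodoethylidene)triphenylphosphorane, which gives (Z)-2-iodo-2-alkenes under kinetic control, places iodine cis and methyl trans to the benzylic carbon, the geometry the ring closure needs.

**Step 10**
Reactants: 16 (2Z,4S,5R,6Z)-5-[(TBS-oxy)methyl]-5-ethyl-2-iodo-4-phenylocta-2,6-diene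
Product: 17 (4Z,6S,7R,8Z)-7-[(TBS-oxy)methyl]-7-ethyl-4-methyl-6-phenyldeca-4,8-dien-2-yne
Conditions: propyne, Pd(PPh3)2Cl2 (5 mol%), CuI (10 mol%), i-Pr2NH, THF, rt
Reagents that add atoms: propyne, CC#C
Why: Sonogashira coupling of an alkenyl iodide with a terminal alkyne proceeds with retention of alkene geometry, so the methyl-capped alkyne ends up cis to the benzylic carbon.

**Step 11**
Reactants: 17 (4Z,6S,7R,8Z)-7-[(TBS-oxy)methyl]-7-ethyl-4-methyl-6-phenyldeca-4,8-dien-2-yne
Product: 19 4α-[(TBS-oxy)methyl]-4β-ethyl-1,3α,7-trimethyl-5β-phenyl-3,3a,4,5-tetrahydro-2H-inden-2-one (3a-H β), via dicobalt hexacarbonyl complex 18 (not isolated)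
Conditions: Co2(CO)8 (1.1 equiv), ClCH2CH2Cl, rt; then n-BuSMe (4 equiv), 83 °C
Reagents that add atoms: dicobalt octacarbonyl Co2(CO)8 (one CO is transferred), [Co].[Co].[C-]#[O+].[C-]#[O+].[C-]#[O+].[C-]#[O+].[C-]#[O+].[C-]#[O+].[C-]#[O+].[C-]#[O+]
Why: Co2(CO)8 binds the C2≡C3 alkyne of 17 as complex 18, the sulfide promotes loss of one CO, the Z-propenyl alkene coordinates and inserts into the Co–C bond of the inner alkyne carbon to give a cobaltacycle, and CO insertion followed by reductive elimination releases the enone. The closest known reaction type is the intramolecular Pauson–Khand reaction of 1,7-enynes to hydrindenones, here with a conjugated enyne and a 1,2-disubstituted alkene. The cyclohexene ring closes by 6-exo insertion that forms the C3a–C7a bond, its four-atom tether being held in reach by the Z-enyne and the quaternary C4 (Thorpe–Ingold effect); the cyclopentenone closes when CO is inserted between C1 and C3, forming C1–C2 and C2–C3. C3 is set relative to C3a by the alkene geometry, since both new bonds add to the same face of the Z-alkene and so place 3-CH3 cis to the C3a–C4 bond (3-H cis to 3a-H); C3a is set relative to C4 and C5 by the alkene face that inserts. The step needs insertion on the face that puts C3 anti to the 5-phenyl group, and this should be secured by a half-chair transition state with phenyl pseudo-equatorial in which the Z-methyl, to avoid allylic strain with the ethyl and siloxymethyl groups on C4, lies over the small C5–H. The neutral conditions should leave the epimerisable C3 centre of 19 untouched.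

**Step 12**
Reactants: 19 dienone
Product: 20 4α-[(TBS-oxy)methyl]-4β-ethyl-1,3α,7-trimethyl-5β-phenyl-3,3a,4,5-tetrahydro-2H-inden-2α-ol (3a-H β)
Conditions: NaBH4, CeCl3·7H2O, MeOH, −40 °C
Reagents that add atoms: none
Why: Luche 1,2-reduction of the dienone, with hydride attacking C2 from the β face opposite the 3-methyl group, should give the 2α-alcohol (hydroxyl cis to 3-methyl) that serves as the directing group.

**Step 13**
Reactants: 20 dienol
Product: 21 4α-[(TBS-oxy)methyl]-4β-ethyl-1β,3α,7-trimethyl-5β-phenyl-2,3,3a,4,5,7a-hexahydro-1H-inden-2α-ol (3a-H β; 7a-H α)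
Conditions: [Ir(cod)(PCy3)(py)]PF6 (5 mol%), H2 (1 atm), CH2Cl2, 0 °C → rt
Reagents that add atoms: none
Why: Hydroxyl-directed hydrogenation with Crabtree's catalyst, in which iridium bound to the 2α-hydroxyl delivers both hydrogens to the α face of the neighbouring tetrasubstituted C1=C7a alkene (7a-H α, hence trans ring fusion, and 1-H α with 1-methyl β), while the remote and hindered C6=C7 alkene lies outside the reach of the bound metal.

**Step 14**
Reactants: 21 alcohol
Product: 23 O-[the inden-2α-yl of 21] S-methyl dithiocarbonate, via sodium xanthate 22 (not isolated)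
Conditions: NaH, CS2, THF, 0 °C → rt; then MeI
Reagents that add atoms: carbon disulfide, S=C=S; iodomethane, CI
Why: Xanthate formation from a secondary alkoxide, carbon disulfide and iodomethane, the first half of a Barton–McCombie deoxygenation, touches no stereocentre.

**Step 15**
Reactants: 23 S-methyl xanthate
Product: 24 tert-butyl{[4β-ethyl-1β,3α,7-trimethyl-5β-phenyl-2,3,3a,4,5,7a-hexahydro-1H-inden-4α-yl]methoxy}dimethylsilane (3a-H β; 7a-H α)
Conditions: Bu3SnH, AIBN (10 mol%), toluene, 100 °C
Reagents that add atoms: none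
Why: Barton–McCombie radical deoxygenation, in which the secondary C2 radical takes hydrogen from Bu3SnH and has no geometrically feasible cyclisation onto the C6=C7 alkene, removes the directing hydroxyl and leaves C2 as the ring methylene.

**Step 16**
Reactants: 24 silyl ether
Product: 25 [4β-ethyl-1β,3α,7-trimethyl-5β-phenyl-2,3,3a,4,5,7a-hexahydro-1H-inden-4α-yl]methanol
Conditions: Bu4NF, THF, rt → 40 °C
Reagents that add atoms: none
Why: Fluoride-mediated cleavage of the silyl ether frees the neopentyl primary alcohol, and nothing else in the hydrocarbon skeleton is sensitive to basic fluoride.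

**Step 17**
Reactants: 25 primary alcohol
Product: 26 4β-ethyl-1β,3α,7-trimethyl-5β-phenyl-2,3,3a,4,5,7a-hexahydro-1H-indene-4α-carbaldehyde
Conditions: Dess–Martin periodinane, NaHCO3, CH2Cl2, rt
Reagents that add atoms: none
Why: Dess–Martin oxidation gives an aldehyde on a quaternary carbon that can neither enolise nor epimerise.

**Step 18**
Reactants: 26 aldehyde
Product: 27 ethyl (2E)-3-[4β-ethyl-1β,3α,7-trimethyl-5β-phenyl-2,3,3a,4,5,7a-hexahydro-1H-inden-4α-yl]-2-methylprop-2-enoate
Conditions: Ph3P=C(CH3)CO2Et, toluene, 110 °C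
Reagents that add atoms: ethyl 2-(triphenylphosphoranylidene)propanoate, CCOC(=O)C(C)=P(c1ccccc1)(c1ccccc1)c1ccccc1
Why: Wittig olefination with a stabilised α-methyl ylide, reversible in its addition step and therefore E-selective, should convert even this hindered neopentyl aldehyde on heating into the (E)-2-methylpropenoate.

**Step 19**
Reactants: 27 ethyl ester
Product: 28 target
Conditions: LiOH, THF/MeOH/H2O, 50 °C; then aq HCl to pH 3
Reagents that add atoms: lithium hydroxide, [Li+].[OH-]
Why: Saponification of the ethyl ester by acyl–oxygen cleavage followed by acidification gives the free acid, the molecule having no base-labile stereocentre and the E geometry being the stable one.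

**Compound list**
1 | furan-2(5H)-one | O=C1OCC=C1 | starting material
2 | phenylboronic acid | OB(O)c1ccccc1 | starting material
3 | (R)-4-phenyldihydrofuran-2(3H)-one | O=C1C[C@H](c2ccccc2)CO1 | intermediate
4 | iodoethane | CCI | starting material
5 | lithium enolate of 3 | [Li+].[O-]C1=C[C@H](c2ccccc2)CO1 | intermediate
6 | (3S,4R)-3-ethyl-4-phenyldihydrofuran-2(3H)-one | O=C1[C@@H](CC)[C@H](c2ccccc2)CO1 | intermediate
7 | benzyl chloromethyl ether | ClCOCc1ccccc1 | starting material
8 | lithium enolate of 6 | [Li+].[O-]C1=C(CC)[C@H](c2ccccc2)CO1 | intermediate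
9 | (3R,4S)-3-[(benzyloxy)methyl]-3-ethyl-4-phenyldihydrofuran-2(3H)-one | O=C1[C@@](CC)(COCc2ccccc2)[C@H](c2ccccc2)CO1 | intermediate
10 | (3R,4S)-3-ethyl-3-(hydroxymethyl)-4-phenyldihydrofuran-2(3H)-one | O=C1[C@@](CC)(CO)[C@H](c2ccccc2)CO1 | intermediate
11 | (3R,4S)-3-[(TBS-oxy)methyl]-3-ethyl-4-phenyldihydrofuran-2(3H)-one | O=C1[C@@](CC)(CO[Si](C)(C)C(C)(C)C)[C@H](c2ccccc2)CO1 | intermediate
12 | (3R,4S)-3-[(TBS-oxy)methyl]-3-ethyl-4-phenyltetrahydrofuran-2-ol (anomer mixture) | OC1[C@@](CC)(CO[Si](C)(C)C(C)(C)C)[C@H](c2ccccc2)CO1 | intermediate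
13 | (2R,3S)-2-[(TBS-oxy)methyl]-2-ethyl-4-hydroxy-3-phenylbutanal | O=C[C@@](CC)(CO[Si](C)(C)C(C)(C)C)[C@H](c1ccccc1)CO | intermediate
14 | (2S,3R,4Z)-3-[(TBS-oxy)methyl]-3-ethyl-2-phenylhex-4-en-1-ol | CC[C@@]([C@H](c1ccccc1)CO)(CO[Si](C)(C)C(C)(C)C)/C=C\C | intermediate
15 | (2S,3R,4Z)-3-[(TBS-oxy)methyl]-3-ethyl-2-phenylhex-4-enal | CC[C@@]([C@H](c1ccccc1)C=O)(CO[Si](C)(C)C(C)(C)C)/C=C\C | intermediate
16 | (2Z,4S,5R,6Z)-5-[(TBS-oxy)methyl]-5-ethyl-2-iodo-4-phenylocta-2,6-diene | CC[C@@]([C@H](c1ccccc1)/C=C(/C)I)(CO[Si](C)(C)C(C)(C)C)/C=C\C | intermediate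
17 | (4Z,6S,7R,8Z)-7-[(TBS-oxy)methyl]-7-ethyl-4-methyl-6-phenyldeca-4,8-dien-2-yne | CC[C@@]([C@H](c1ccccc1)/C=C(/C)C#CC)(CO[Si](C)(C)C(C)(C)C)/C=C\C | intermediate
18 | hexacarbonyldicobalt complex of the C2≡C3 alkyne of 17 | CC[C@@]([C@H](c1ccccc1)/C=C(/C)C23[Co]4(=C=O)(=C=O)(=C=O)[Co]2(=C=O)(=C=O)(=C=O)C34C)(CO[Si](C)(C)C(C)(C)C)/C=C\C | intermediate
19 | 4α-[(TBS-oxy)methyl]-4β-ethyl-1,3α,7-trimethyl-5β-phenyl-3,3a,4,5-tetrahydro-2H-inden-2-one (3a-H β) | CC[C@@]1(CO[Si](C)(C)C(C)(C)C)[C@H]2C(C(C)=C[C@H]1c1ccccc1)=C(C)C(=O)[C@H]2C | intermediate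
20 | 2α-alcohol of 19 (2-OH cis to 3-CH3) | CC[C@@]1(CO[Si](C)(C)C(C)(C)C)[C@H]2C(C(C)=C[C@H]1c1ccccc1)=C(C)[C@@H](O)[C@H]2C | intermediate
21 | 4α-[(TBS-oxy)methyl]-4β-ethyl-1β,3α,7-trimethyl-5β-phenyl-2,3,3a,4,5,7a-hexahydro-1H-inden-2α-ol (3a-H β; 7a-H α) | CC[C@@]1(CO[Si](C)(C)C(C)(C)C)[C@H]2[C@H](C(C)=C[C@H]1c1ccccc1)[C@H](C)[C@@H](O)[C@H]2C | intermediate
22 | sodium xanthate (O-alkyl dithiocarbonate salt) of 21 | CC[C@@]1(CO[Si](C)(C)C(C)(C)C)[C@H]2[C@H](C(C)=C[C@H]1c1ccccc1)[C@H](C)[C@@H](OC(=S)[S-])[C@H]2C.[Na+] | intermediate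
23 | S-methyl xanthate of 21 | CC[C@@]1(CO[Si](C)(C)C(C)(C)C)[C@H]2[C@H](C(C)=C[C@H]1c1ccccc1)[C@H](C)[C@@H](OC(=S)SC)[C@H]2C | intermediate
24 | tert-butyl{[4β-ethyl-1β,3α,7-trimethyl-5β-phenyl-2,3,3a,4,5,7a-hexahydro-1H-inden-4α-yl]methoxy}dimethylsilane (3a-H β; 7a-H α) | CC[C@@]1(CO[Si](C)(C)C(C)(C)C)[C@H]2[C@H](C(C)=C[C@H]1c1ccccc1)[C@H](C)C[C@H]2C | intermediate
25 | [4β-ethyl-1β,3α,7-trimethyl-5β-phenyl-2,3,3a,4,5,7a-hexahydro-1H-inden-4α-yl]methanol | CC[C@@]1(CO)[C@H]2[C@H](C(C)=C[C@H]1c1ccccc1)[C@H](C)C[C@H]2C | intermediate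
26 | 4β-ethyl-1β,3α,7-trimethyl-5β-phenyl-2,3,3a,4,5,7a-hexahydro-1H-indene-4α-carbaldehyde | CC[C@@]1(C=O)[C@H]2[C@H](C(C)=C[C@H]1c1ccccc1)[C@H](C)C[C@H]2C | intermediate
27 | ethyl (2E)-3-[4β-ethyl-1β,3α,7-trimethyl-5β-phenyl-2,3,3a,4,5,7a-hexahydro-1H-inden-4α-yl]-2-methylprop-2-enoate | CC[C@@]1(/C=C(\C)C(=O)OCC)[C@H]2[C@H](C(C)=C[C@H]1c1ccccc1)[C@H](C)C[C@H]2C | intermediate
28 | (2E)-3-[(1R,3R,3aR,4S,5S,7aR)-4-ethyl-1,3,7-trimethyl-5-phenyl-2,3,3a,4,5,7a-hexahydro-1H-inden-4-yl]-2-methylprop-2-enoic acid | CC[C@@]1(/C=C(\C)C(=O)O)[C@H]2[C@H](C(C)=C[C@H]1c1ccccc1)[C@H](C)C[C@H]2C | target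

**Step count and risks**
Total steps: 19. Longest linear sequence: 19 steps, from furan-2(5H)-one 1 to the target 28.

Step 11 (most at risk). Insertion of the 1,2-disubstituted Z-alkene into the cobalt–carbon bond may be too slow, so that decomplexation, Z-to-E isomerisation of the propenyl group or reduction of the alkyne take over; the two alkene faces may also be differentiated too weakly.

Step 13. Addition of hydrogen to the tetrasubstituted C1=C7a alkene from its more hindered α face may be slow, and under forcing the conjugated ring-A alkene C6=C7 may be reduced or shifted as well. The fallback masks C6=C7 as an epoxide while the reduction is done; the cost is a more crowded C1=C7a alkene. It sets out from dienone 19: m-CPBA (NaHCO3, CH2Cl2, 0 °C) should epoxidise the electron-richer γ,δ-alkene, anti to phenyl, to give epoxy enone F1. Luche reduction gives epoxy alcohol F2. The directed hydrogenation of step 13, now on a substrate with a single C=C bond, gives saturated epoxy alcohol F3. Deoxygenation of the epoxide with PPh3 and catalytic CH3ReO3 (toluene, 60 °C) restores C6=C7 and returns to the route at alcohol 21.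

Step 9. The basic iodo-ylide may epimerise the α-phenyl aldehyde, add sluggishly to the crowded carbonyl group or give incomplete Z selectivity. The fallback builds the trisubstituted alkene by two stereospecific cross-couplings on a 1,1-dihaloalkene. It sets out from aldehyde 15: PPh3/CBrCl3 (CH3CN, rt, neutral) gives 1,1-dichloroalkene F4. Trans-selective Negishi monomethylation (Me2Zn, Pd(DPEphos)Cl2, THF) replaces the chloride trans to the bulky benzylic carbon and gives (Z)-chloroalkene F5. Negishi coupling of the remaining chloride with 1-propynylzinc chloride (Pd(t-Bu3P)2, THF, 60 °C) proceeds with retention and returns to the route at dienyne 17.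

**Further compounds**
F1 | step 13 | 6α,7α-epoxide of dienone 19 | CC[C@@]1(CO[Si](C)(C)C(C)(C)C)[C@H]2C([C@]3(C)O[C@@H]3[C@H]1c1ccccc1)=C(C)C(=O)[C@H]2C
F2 | step 13 | 2α-alcohol of F1 | CC[C@@]1(CO[Si](C)(C)C(C)(C)C)[C@H]2C([C@]3(C)O[C@@H]3[C@H]1c1ccccc1)=C(C)[C@@H](O)[C@H]2C
F3 | step 13 | 6α,7α-epoxide of alcohol 21 (1-H α; 7a-H α) | CC[C@@]1(CO[Si](C)(C)C(C)(C)C)[C@H]2[C@H]([C@]3(C)O[C@@H]3[C@H]1c1ccccc1)[C@H](C)[C@@H](O)[C@H]2C
F4 | step 9 | (3S,4R,5Z)-4-[(TBS-oxy)methyl]-1,1-dichloro-4-ethyl-3-phenylhepta-1,5-diene | CC[C@@]([C@H](c1ccccc1)C=C(Cl)Cl)(CO[Si](C)(C)C(C)(C)C)/C=C\C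
F5 | step 9 | (2Z,4S,5R,6Z)-5-[(TBS-oxy)methyl]-2-chloro-5-ethyl-4-phenylocta-2,6-diene | CC[C@@]([C@H](c1ccccc1)/C=C(/C)Cl)(CO[Si](C)(C)C(C)(C)C)/C=C\C
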